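**Assumption:** Didemnidine B has no stereocentre and is achiral, so the request for a single enantiomer needs no action. It is drawn and made as the free base; conversion to a salt for storage is not counted as a step.

## The problem

Didemnidine B is a 6-bromoindole that carries at C3 a two-carbon α-ketoamide (glyoxamide). The amide nitrogen is N1 of spermidine, the nitrogen at the three-carbon end, while N4 (secondary) and N8 (primary, four-carbon end) stay free. No ring has to be built: 6-bromoindole is a commodity that fixes the bromine position, and C3 of indole is its natural nucleophilic site. The difficulty lies in the chain: one acyl group must go to exactly one of three nitrogens, and the two primary ones, N1 and N8, differ only by one CH2 in their tether to N4. The conventional answer is protection of N4 and N8, which makes the triamine reagent cost more steps than the rest of the molecule. The groups that limit the chemistry are: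
- the C6–Br bond, which rules out hydrogenolysis, Pd(0) and strongly reducing or radical conditions;
- the α-dicarbonyl unit;
- the free indole N–H;
- the very polar, doubly basic product.

The feature that makes the key step possible is the six-atom array formed by the amide carbonyl carbon, N1, the three CH2 carbons and N4. A bond from that carbon to N4 closes a six-membered 1,3-diazinane (hexahydropyrimidine) ring. N8 lies four carbons beyond N4 and could reach the same carbon only through a seven-membered 1,3-diazepane. A second feature helps: the ketone is an indol-3-yl ketone, a vinylogous amide of the indole nitrogen (N1–C2=C3–C=O). In a keto-aldehyde precursor only the aldehyde carbon is therefore a reactive electrophile.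

## Retrosynthesis

**7 to 6.** The target 7 is read as the ring-opened hydrate of cyclic amidine 6. The bond between the amide carbon and N4 is formed in the retro direction, and the amide oxygen is returned as water. The neighbouring cut, the amide C–N1 bond, would need a spermidine blocked at N4 and N8. In 6 the positional question is already answered by the ring, because the amidine carbon is bonded to N1 and N4 and cannot be bonded to N8. The forward reaction must add water at the amidinium carbon, not at the ketone, and must open the ring to the secondary N1 amide.

**6 to 5.** Amidine 6 is the dehydrogenation product of cyclic aminal 5; only the N1–H and C2–H hydrogens are removed. The forward reaction must oxidise the aminal without touching N8, the indole or the C–Br bond. The C2–H is both aminal and α to the ketone, so it is the most easily removed hydrogen in the molecule.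

**5 to 3 + 4.** Both C–N bonds at the aminal carbon are cut, which gives keto-aldehyde 3 and unprotected spermidine 4. This removes the whole triamine in one cut and leaves a ten-carbon achiral precursor. The forward condensation is reversible and must settle on the six-membered N1/N4 aminal, the same preference that formaldehyde shows with spermidine.

**3 to 2 to 1.** The aldehyde C–H of 3 is traced to the C–Cl of acid chloride 2 (reduction). The C3–C bond of 2 is traced to 6-bromoindole 1 and oxalyl chloride (uncatalysed Friedel–Crafts acylation). Both are standard for indol-3-ylglyoxyl compounds and tolerate the aryl bromide.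

## Roads not taken

**Alternative 1:** The most obvious cut is the amide C–N1 bond. Acid chloride 2 would acylate N4,N8-di-Boc-spermidine A1 to give the di-Boc amide A2, and acid would remove both carbamates from A2.
- This is reliable, but the positional problem is only moved into A1. A1 must be bought or made from putrescine in three further operations (mono-cyanoethylation, double Boc protection, nitrile reduction).
- That comes to about six steps and two protecting groups against three steps and none.
- Leaving the protection out is not a remedy. Free spermidine 4 would tell primary from secondary nitrogen but not N1 from N8, so the N8 amide A3 would form beside the target, and over-acylation would add to the loss. A3 differs from the target only in the place of one CH2 and would be hard to separate from it.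

**Alternative 2:** Cut the N4–CH2 bond on the propyl side. Acid chloride 2 and 3,3-diethoxypropan-1-amine would give the acetal amide A4. Hydrolysis of A4 would give the β-amido aldehyde A5, and reductive amination of A5 with an excess of symmetric putrescine would give the target.
- The symmetry of putrescine removes the N1/N8 question, which is attractive.
- The cost is four steps, an aldehyde A5 that is prone to elimination, and a hydride reagent used next to the keto group.
- Over-alkylation is also a problem: twice at one nitrogen, or once at each end of the diamine. It can be suppressed only by a large excess of diamine and a difficult polyamine separation.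
- The chosen plan uses the 1,3-relationship of N1 and N4 actively and forms no C–N bond that can over-react.

**Alternative 3:** Cut the C3–CO bond together with the CO–N bond. A Pd-catalysed double aminocarbonylation of 6-bromo-3-iodo-1H-indole A6 with CO and amine A1 would lead to A2.
- This needs oxidative addition at the C3–I bond of A6 without touching C6–Br, and double over single CO insertion, on a free indole N–H.
- It still needs the protected triamine A1 and a deprotection of A2. The hard part of the target, the choice of nitrogen, is not addressed at all.

Key step: step 3

## Route

**Step 1**
Reactants: 1 6-bromo-1H-indole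
Product: 2 2-(6-bromo-1H-indol-3-yl)-2-oxoacetyl chloride
Conditions: (COCl)2 (1.3 equiv), Et2O, 0 °C to rt; solid collected by filtration under N2 and used directly
Reagents that add atoms: oxalyl chloride, O=C(Cl)C(=O)Cl
Why: Uncatalysed Friedel–Crafts acylation at indole C3, the most nucleophilic position; the product is a deactivated 3-acylindole, so it should not react a second time, and the C6–Br bond is inert to these conditions.

**Step 2**
Reactants: 2 2-(6-bromo-1H-indol-3-yl)-2-oxoacetyl chloride
Product: 3 2-(6-bromo-1H-indol-3-yl)-2-oxoacetaldehyde (6-bromoindol-3-ylglyoxal, which may be handled as its hydrate)
Conditions: Bu3SnH (1.1 equiv), EtOAc, 0 °C to rt, N2, no initiator, light excluded; trituration with hexane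
Reagents that add atoms: none
Why: Tin hydride reduction of an acyl chloride to the aldehyde, a standard entry to indol-3-ylglyoxals; the indol-3-yl ketone is a vinylogous amide and should not be reduced, and without initiator or heat the aryl bromide should survive.

**Step 3**
Reactants: 3 2-(6-bromo-1H-indol-3-yl)-2-oxoacetaldehyde; 4 spermidine [N1-(3-aminopropyl)butane-1,4-diamine]
Product: 7 didemnidine B [N-{3-[(4-aminobutyl)amino]propyl}-2-(6-bromo-1H-indol-3-yl)-2-oxoacetamide], via cyclic aminal 5 (not isolated), via cyclic amidine 6 (not isolated)
Conditions: 4 (1.0 equiv), TFA (1.0 equiv), CH2Cl2/MeOH, 0 °C; then 3, 3 Å MS, 0 °C to rt; NBS (1.05 equiv), 0 °C to rt; then aq K2CO3 (pH about 10), rt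
Reagents that add atoms: water, O
Why: Proposed new method: the aldehyde carbon of 3 condenses with N1 of 4 and the α-keto iminium is closed by N4 in a reversible 6-endo-trig cyclisation to the 1,3-diazinane 5, which should be the thermodynamic sink because N8 can offer only a seven-membered 1,3-diazepane or an open imine. The one equivalent of TFA should rest on N8, the most basic nitrogen once N1 and N4 are aminal nitrogens next to an acyl group, so that NBS meets only the ring N1–H; N-bromination and loss of HBr across N1–C2, eased because C2–H is α to the ketone, should give amidine 6 as its salt. Aqueous carbonate then adds water at the amidinium carbon and the 2-hydroxy-1,3-diazinane opens to the amide. The two ring-opened amides (acyl on N1 or on N4) interconvert through this same six-membered tetrahedral intermediate, and the secondary N1 amide 7 is expected to prevail because it is planar, unhindered and held by an N–H···O=C contact to the ketone, whereas a tertiary N4 α-ketoamide must twist. The closest known reaction types are the one-pot NBS conversion of aldehydes and 1,2- or 1,3-diamines into imidazolines and tetrahydropyrimidines, the ring-opening hydrolysis of cyclic amidines to N-acyl diamines, the oxidative amidation of arylglyoxals to α-ketoamides, and the formaldehyde tether across N1 and N4 of spermidine; new is their union on an unprotected triamine so that ring size alone picks the acylated nitrogen. The only ring closed is the transient 1,3-diazinane, whose aminal carbon is a racemic stereocentre erased on oxidation, so no stereocontrol is needed. The selectivities needed are N1 over N8 (ring size), aminal oxidation over oxidation of N8 (protonation), water attack at the amidinium carbon and not at the ketone (the vinylogous-amide ketone is a poor electrophile, which should also suppress the Cannizzaro-type hydride shift of arylglyoxal hemiaminals), and survival of C6–Br and the indole (no metal, no reductant, and a 3-acylindole is deactivated towards NBS).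

## Compound list

1 | 6-bromo-1H-indole | Brc1ccc2cc[nH]c2c1 | starting material
2 | 2-(6-bromo-1H-indol-3-yl)-2-oxoacetyl chloride | O=C(Cl)C(=O)c1c[nH]c2cc(Br)ccc12 | intermediate
3 | 2-(6-bromo-1H-indol-3-yl)-2-oxoacetaldehyde | O=CC(=O)c1c[nH]c2cc(Br)ccc12 | intermediate
4 | spermidine, N1-(3-aminopropyl)butane-1,4-diamine | NCCCCNCCCN | starting material
5 | [1-(4-aminobutyl)-1,3-diazinan-2-yl](6-bromo-1H-indol-3-yl)methanone (racemic at the aminal carbon, present as its N8 ammonium salt) | O=C(c1c[nH]c2cc(Br)ccc12)C1NCCCN1CCCCN | intermediate (not isolated)
6 | [1-(4-aminobutyl)-1,4,5,6-tetrahydropyrimidin-2-yl](6-bromo-1H-indol-3-yl)methanone (present as its salt) | O=C(c1c[nH]c2cc(Br)ccc12)C1=NCCCN1CCCCN | intermediate (not isolated)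
7 | didemnidine B, N-{3-[(4-aminobutyl)amino]propyl}-2-(6-bromo-1H-indol-3-yl)-2-oxoacetamide | NCCCCNCCCNC(=O)C(=O)c1c[nH]c2cc(Br)ccc12 | target

## Step count and risk

Total steps: 3. Longest linear sequence: 3 (1 to 2 to 3 to 7; spermidine 4 is bought).

**Step 3 (key step, proposed new method).** Three things could go wrong, in order of likelihood.
- The hydrated amidine may open mainly by cleavage of the C2–N1 bond, which puts the acyl group on N4, and the N4-to-N1 acyl shift may then be too slow at a pH that is still safe. If forced, the acyl group could also move on to N8 through a seven-membered intermediate.
- N-bromination may not stay on the aminal N–H. The open-chain imine tautomer or a partly deprotonated N8 could be halogenated, which leads to oxidative deamination of the chain.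
- Hydroxide may attack the ketone of the 2-acylamidinium and cleave the C–C bond.

Fallback (known chemistry; the chain is built stepwise and no ring selects the nitrogen): it sets out from acid chloride 2. With an excess of symmetric 1,3-diaminopropane, 2 should give N-(3-aminopropyl)-2-(6-bromo-1H-indol-3-yl)-2-oxoacetamide F1. Reductive amination of F1 with tert-butyl N-(4-oxobutyl)carbamate (NaBH(OAc)3, DCE) should give tert-butyl N-{4-[(3-{[2-(6-bromo-1H-indol-3-yl)-2-oxoacetyl]amino}propyl)amino]butyl}carbamate F2. TFA in CH2Cl2 removes the Boc group, and the sequence comes back to the route at target 7.

**Step 2.** Tin-centred radicals may abstract the C6 bromine, the α-ketoacyl radical may lose CO, or reduction may continue past the aldehyde. Removal of tin residues from a polar, hydrate-forming aldehyde may also be incomplete and carry over into step 3.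

Fallback: it sets out from indole 1. Friedel–Crafts acetylation at C3 (AcCl, Et2AlCl, CH2Cl2, 0 °C) should give 1-(6-bromo-1H-indol-3-yl)ethan-1-one F3. Riley oxidation of the methyl ketone (SeO2, dioxane/H2O, reflux) should give the keto-aldehyde, and the sequence comes back to the route at compound 3.

**Step 1.** This is the safest step. What may go wrong is hydrolysis of the acid chloride during filtration and transfer, and some acylation at the indole nitrogen if excess reagent and warming are used. Either would lower the quality of the material sent to the tin hydride step.

Fallback: it sets out from indole 1 and avoids any acid chloride of the glyoxylic acid. C3 chloroacetylation (ClCH2COCl, pyridine, dioxane) should give 1-(6-bromo-1H-indol-3-yl)-2-chloroethan-1-one F4. Kornblum oxidation (DMSO, NaHCO3, catalytic NaI, heat) should convert the CH2Cl group into the aldehyde, and the sequence comes back to the route at compound 3.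

## Further compounds

F1 | step 3 | N-(3-aminopropyl)-2-(6-bromo-1H-indol-3-yl)-2-oxoacetamide | NCCCNC(=O)C(=O)c1c[nH]c2cc(Br)ccc12
F2 | step 3 | tert-butyl N-{4-[(3-{[2-(6-bromo-1H-indol-3-yl)-2-oxoacetyl]amino}propyl)amino]butyl}carbamate | CC(C)(C)OC(=O)NCCCCNCCCNC(=O)C(=O)c1c[nH]c2cc(Br)ccc12
F3 | step 2 | 1-(6-bromo-1H-indol-3-yl)ethan-1-one | CC(=O)c1c[nH]c2cc(Br)ccc12
F4 | step 1 | 1-(6-bromo-1H-indol-3-yl)-2-chloroethan-1-one | O=C(CCl)c1c[nH]c2cc(Br)ccc12
A1 | alternative 1 | N4,N8-di-Boc-spermidine, tert-butyl N-(3-aminopropyl)-N-{4-[(tert-butoxycarbonyl)amino]butyl}carbamate | NCCCN(CCCCNC(=O)OC(C)(C)C)C(=O)OC(C)(C)C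
A2 | alternative 1 | N4,N8-di-Boc-didemnidine B | CC(C)(C)OC(=O)NCCCCN(CCCNC(=O)C(=O)c1c[nH]c2cc(Br)ccc12)C(=O)OC(C)(C)C
A3 | alternative 1 | N-{4-[(3-aminopropyl)amino]butyl}-2-(6-bromo-1H-indol-3-yl)-2-oxoacetamide (N8 regioisomer) | NCCCNCCCCNC(=O)C(=O)c1c[nH]c2cc(Br)ccc12
A4 | alternative 2 | 2-(6-bromo-1H-indol-3-yl)-N-(3,3-diethoxypropyl)-2-oxoacetamide | CCOC(OCC)CCNC(=O)C(=O)c1c[nH]c2cc(Br)ccc12
A5 | alternative 2 | 2-(6-bromo-1H-indol-3-yl)-2-oxo-N-(3-oxopropyl)acetamide | O=CCCNC(=O)C(=O)c1c[nH]c2cc(Br)ccc12
A6 | alternative 3 | 6-bromo-3-iodo-1H-indole | Ic1c[nH]c2cc(Br)ccc12
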